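1. In the red run Gu overtakes Qa at about 7.08 h, later than the 3.39 h read from the violet run. That is twice as long, with [Gy] and [Uv] at half of violet's.

all flasks: Uv 1 mol%

| run | Gy | remark | time |
|---|---|---|---|
| violet | 0.82 M | the very flask that is asked about, followed so far |  |
| red | 0.41 M | run made earlier |  |
| flask | 0.82 M |  | 15 h |

| run | time / h | Gu / % | Qa / % |
|---|---|---|---|
| violet | 0.833 | 2.9 | 22.9 |
| violet | 2.00 | 17.2 | 35.4 |
| violet | 2.50 | 20.6 | 34.3 |
| violet | 4.00 | 36.8 | 27.5 |
| violet | 5.00 | 44.9 | 26.2 |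
| red | 1.00 | 1.5 | 16.3 |
| red | 2.50 | 7.1 | 32.0 |
| red | 5.00 | 21.2 | 34.0 |
| red | 8.00 | 33.4 | 27.7 |
| red | 10.0 | 43.4 | 24.8 |

(standard deviation of a reading: 1 percentage point)

* ratio of Gu to Qa at 100 s
* ratio of Gu to Qa at 15 h

- the earlier runs were read with a standard deviation of 1 percentage point
- steps thought possible: Jy <-> Gy; Qa + Uv <-> Gu + Uv; Gy + Uv <-> Qa + Uv; Gu <-> Jy

2. So two times matter: the crossing time, when Gu and Qa stand level, and the time you ask about. At 15 h violet stands at 4.42. This clock reading is the time asked about divided by the crossing time.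

3. At 100 s the violet reading is far below the crossing, so I scale the ratio at the first violet reading, 0.127, in step with time, and get 0.00422.

4. The time 15 h lies later than the last violet reading, so I commit to no figure there.

5. The forecast gives 0.0045 for the early ratio, a little above mine, and 9 for the late one, between 4 and 20, “with wide uncertainty”.

6. The flask gives 0.00454 and 12.0.

    Jy ⇌ Gy (k = 6.30 × 10⁻⁷ s⁻¹)
    Qa + Uv ⇌ Gu + Uv, rate k2*[Uv]*[Qa] forward; the back reaction follows from the equilibrium constant (K = 24.0, k = 0.0110 M⁻¹ s⁻¹)
    Gy + Uv ⇌ Qa + Uv, rate k3*[Gy]*[Uv] forward; the back reaction follows from the equilibrium constant (K = 1.80, k = 0.0160 M⁻¹ s⁻¹)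
    Gu ⇌ Jy (K = 0.320, k = 8.90 × 10⁻⁷ s⁻¹)

7. In the flask Gu and Qa stand level at 3.50 h, and 15 h lies later than that, at the clock reading of 4.42 taken from violet. The step from Qa to Gu, both ways, has the largest single effect on the late ratio: the run without it gives 0.0257 instead of 12.0, and Gu and Qa do not come level by 15 h. Charging 1.4 M of Gy lifts the reading to 7.55 and the ratio to 21.5; 1.7 mol% of Uv gives a reading of 7.51 and a ratio of 21.4.

The numbers in the tables come from a simulation for substances that don't exist, noise included.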